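**Retrosynthetic overview**
1. Key bond: the CO–CO bond that becomes C4–C5 of the quinone joins two carbonyl carbons. It is made by adding the acyl anion generated from 1-bromodocosane (1), Li and CO to the ester carbonyl of methyl propanoate (2), giving hexacosane-3,4-dione (6).
2. Ring bonds C1–C6 and C2–C3: both α-methylenes of 6 are acylated by diethyl oxalate (7), which supplies C1 and C2, giving the target (11).
3. Ring order: the quinone is the only ring and is closed in the last step.

Assumption: the side chain is read as unbranched henicosyl (21 carbons); the molecule has no stereocentre and no stereogenic double bond, so there is no enantiomer to select.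

**Step 1**
Reactants: 1 1-bromodocosane; 2 methyl propanoate
Product: 6 hexacosane-3,4-dione, via docosyllithium 3 (not isolated), via tricosanoyllithium 4 (not isolated), via lithium 3-methoxy-4-oxohexacosan-3-olate 5 (not isolated)
Conditions: 1, Li (wire, 1% Na, 2.2 equiv), Et2O, 0 °C; titrated solution of 3 added over 2 h to 2 (1.5 equiv) in THF/Et2O/pentane 4:4:1 (0.05 M) under a steady stream of CO (1 atm), −110 °C; 1 h, then warm to rt; 1 M HCl
Reagents that add atoms: carbon monoxide, [C-]#[O+]
Why: Seyferth-type direct nucleophilic acylation of an ester: at −110 °C the primary alkyllithium 3 inserts CO faster than it attacks the ester, the acyllithium 4 (a true acyl anion) is trapped at once by the ester carbonyl of 2, and the lithium hemiketal alkoxide 5 does not collapse until the acidic work-up, so no second addition occurs; no stereocentre is formed.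

**Step 2**
Reactants: 6 hexacosane-3,4-dione; 7 diethyl oxalate
Product: 11 3-henicosyl-2,5-dihydroxy-6-methylcyclohexa-2,5-diene-1,4-dione, via ethyl 3-methyl-2,4,5-trioxoheptacosanoate 8 (not isolated), via ethyl 3-henicosyl-2,4,5-trioxoheptanoate 9 (not isolated), via disodium 2-henicosyl-5-methyl-3,6-dioxocyclohexa-1,4-diene-1,4-diolate 10 (not isolated)
Conditions: NaOEt (3 equiv), 7 (1.5 equiv), EtOH/THF, N2, slow addition of 6 at 0 °C, then reflux; 2 M HCl
Reagents that add atoms: none
Why: Double Claisen condensation: ketone–oxalate C-acylation at either α-methylene gives 8 or 9 (formed side by side as sodium enolates), each closes through its remaining α-methylene onto the ester in the same intramolecular Claisen that ends the Fichter dihydroxyquinone synthesis, and the six-membered tetraone is drawn out of all equilibria as the vinylogous carboxylate dianion 10, which is protonated to 11 on work-up; no stereocentre is formed.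

**Compound list**
1 | 1-bromodocosane | CCCCCCCCCCCCCCCCCCCCCCBr | starting material
2 | methyl propanoate | CCC(=O)OC | starting material
3 | docosyllithium | [Li]CCCCCCCCCCCCCCCCCCCCCC | intermediate
4 | tricosanoyllithium | [Li]C(=O)CCCCCCCCCCCCCCCCCCCCCC | intermediate
5 | lithium 3-methoxy-4-oxohexacosan-3-olate | CCC([O-])(OC)C(=O)CCCCCCCCCCCCCCCCCCCCCC.[Li+] | intermediate
6 | hexacosane-3,4-dione | CCC(=O)C(=O)CCCCCCCCCCCCCCCCCCCCCC | intermediate
7 | diethyl oxalate | CCOC(=O)C(=O)OCC | starting material
8 | ethyl 3-methyl-2,4,5-trioxoheptacosanoate | CCOC(=O)C(=O)C(C)C(=O)C(=O)CCCCCCCCCCCCCCCCCCCCCC | intermediate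
9 | ethyl 3-henicosyl-2,4,5-trioxoheptanoate | CCOC(=O)C(=O)C(CCCCCCCCCCCCCCCCCCCCC)C(=O)C(=O)CC | intermediate
10 | disodium 2-henicosyl-5-methyl-3,6-dioxocyclohexa-1,4-diene-1,4-diolate | CCCCCCCCCCCCCCCCCCCCCC1=C([O-])C(=O)C(C)=C([O-])C1=O.[Na+].[Na+] | intermediate
11 | 3-henicosyl-2,5-dihydroxy-6-methylcyclohexa-2,5-diene-1,4-dione | CCCCCCCCCCCCCCCCCCCCCC1=C(O)C(=O)C(C)=C(O)C1=O | target

**Step count and risk**
Total steps: 2. Longest linear sequence: 2 (1 → 6 → 11).

The route has only two steps, so both are ranked here, the riskier first; there is no third step to name.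

1. Step 1. The C22 organolithium and its adduct may come out of solution at −110 °C, and direct attack of 3 on the ester or enolisation of the ester competes with carbonylation. Fallback, setting out from 1 and coming back at 6: replace the free acyllithium by a masked acyl anion. 1,3-Dithiane is deprotonated (n-BuLi, THF, −30 °C) and alkylated with 1 to give 2-docosyl-1,3-dithiane F1. A second deprotonation (n-BuLi, THF, −20 to 0 °C) and acylation with N-methoxy-N-methylpropanamide gives 1-(2-docosyl-1,3-dithian-2-yl)propan-1-one F2, in which the same CO–CO bond has been made by an acyl anion equivalent. Oxidative removal of the dithiane (PhI(O2CCF3)2, MeCN/THF/H2O, 0 °C) releases 6.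

2. Step 2. The free 1,2-diketone can self-condense by aldol reaction before it is oxalylated, and bis-oxalylation can compete with ring closure. Fallback, setting out from 1 and coming back at 8: carry out the first Claisen on the mono-masked diketone, which has one enolisable position and no free 1,2-dione. 2-Docosyl-1,3-dithiane F1 and 1-(2-docosyl-1,3-dithian-2-yl)propan-1-one F2 are made from 1 as described above. The lithium enolate of F2 (LiN(SiMe3)2, THF, −78 °C) is acylated with 7 to give ethyl 4-(2-docosyl-1,3-dithian-2-yl)-3-methyl-2,4-dioxobutanoate F3. Unmasking with a near-stoichiometric amount of PhI(O2CCF3)2 in aqueous MeCN/THF gives 8 as a single regioisomer, which is then closed separately with NaOEt and acidified to reach 11 by way of 10.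

**Further compounds**
F1 | step 1 | 2-docosyl-1,3-dithiane | CCCCCCCCCCCCCCCCCCCCCCC1SCCCS1
F2 | step 1 | 1-(2-docosyl-1,3-dithian-2-yl)propan-1-one | CCC(=O)C1(CCCCCCCCCCCCCCCCCCCCCC)SCCCS1
F3 | step 2 | ethyl 4-(2-docosyl-1,3-dithian-2-yl)-3-methyl-2,4-dioxobutanoate | CCOC(=O)C(=O)C(C)C(=O)C1(CCCCCCCCCCCCCCCCCCCCCC)SCCCS1
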